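**Plan**

1. Numbering (bicyclo[3.3.1]nonane): C1 and C5 are the bridgeheads, C2–C3–C4 the enolised 1,3-diketone bridge (aroyl on C3), C6–C7–C8 the carbon bridge, C9 the bridging ketone; ring A = C1, C9, C5, C6, C7, C8; ring B = C1, C2, C3, C4, C5, C9.
2. Enabling feature: C2, C4 and C9 are the three carbonyls of a dearomatised acylphloroglucinol (ring B, a cyclised triketide), and C9 belongs to both six-membered rings. C5, alpha to C4, can therefore be acylated by C9 and then, as the carbon between C4 and C9, alkylated by C6.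
3. Retrosynthesis: cut C5–C6 and C5–C9 (both rings in one operation) to the δ-lactone 19, whose carbonyl is C9 and whose O–CH2 is C6. Then cut C3–C4 and C3–aroyl (two acylations of an acetyl group), C1–prenyl, C8–CH3, C1=C8 with the ester (Knoevenagel lactone), C8–homoprenyl and C6–C7.
4. Forward: chiral β-hydroxy ketone (steps 1–4), temporary δ-lactone ring (step 5), the adjacent quaternary centres C8 and C1 on that ring (steps 6, 7), triketide side chain (steps 8–10), ring B then ring A in one flask with loss of the lactone (step 11), desilylation (step 12).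
5. Stereochemistry: C7 from an oxazolidinone auxiliary (step 2); C8 by cuprate addition anti to the C7 prenyl group; C1 by allylation on the face away from the C7 and C8 chains; C5 is forced by the bridge from C1.

Key step: step 11

Remark: β-di- and tricarbonyl compounds are drawn as one tautomer; the enolisable carbon between the carbonyl groups of 12 (lactone C3) and of 19 (the triacylmethane carbon) is not a fixed stereocentre and is left undefined.

**Step 1**
Reactants: 1 5-methylhex-4-enoic acid; 2 (R)-4-benzyloxazolidin-2-one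
Product: 3 (R)-4-benzyl-3-(5-methylhex-4-enoyl)oxazolidin-2-one
Conditions: PivCl, Et3N, THF, −20 °C; then 2, LiCl, −20 °C → rt
Reagents that add atoms: none
Why: N-acylation of the oxazolidinone through the pivaloyl mixed anhydride (LiCl/Et3N protocol) should proceed cleanly; no stereocenter is formed, and the auxiliary supplies the element that will set C7.

**Step 2**
Reactants: 3 (R)-4-benzyl-3-(5-methylhex-4-enoyl)oxazolidin-2-one
Product: 4 (R)-4-benzyl-3-[(S)-2-(hydroxymethyl)-5-methylhex-4-enoyl]oxazolidin-2-one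
Conditions: TiCl4, i-Pr2NEt, CH2Cl2, 0 °C; then s-trioxane (1.0 equiv), TiCl4, 0 °C
Reagents that add atoms: s-trioxane, C1OCOCO1
Why: Evans-type asymmetric hydroxymethylation (aldol addition of the chelated Z titanium enolate to TiCl4-activated formaldehyde) should deliver the electrophile to the enolate face opposite the benzyl group, which gives the (S) centre that becomes C7; the enolate is far more nucleophilic than the trisubstituted alkene.

**Step 3**
Reactants: 4 (R)-4-benzyl-3-[(S)-2-(hydroxymethyl)-5-methylhex-4-enoyl]oxazolidin-2-one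
Product: 5 (S)-2-(hydroxymethyl)-N-methoxy-N,5-dimethylhex-4-enamide
Conditions: MeNH(OMe)·HCl, AlMe3, CH2Cl2, 0 °C → rt
Reagents that add atoms: N,O-dimethylhydroxylamine hydrochloride, CNOC.Cl
Why: Weinreb amide formation by AlMe3-mediated transamination of the acyl oxazolidinone is assisted by the β-hydroxyl group and should free the auxiliary without enolising the α-centre.

**Step 4**
Reactants: 5 (S)-2-(hydroxymethyl)-N-methoxy-N,5-dimethylhex-4-enamide; 6 5-bromo-2-methylpent-2-ene
Product: 8 (S)-5-(hydroxymethyl)-2,10-dimethylundeca-2,9-dien-6-one, via 4-methylpent-3-en-1-ylmagnesium bromide 7 (not isolated)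
Conditions: 6, Mg, THF, 40 °C; then 5 (one third equiv), THF, −20 → 0 °C; aq. NH4Cl
Reagents that add atoms: none
Why: Weinreb ketone synthesis: one equivalent of the Grignard reagent deprotonates the hydroxyl and the next adds to give a stable magnesium chelate that collapses to the ketone only on quench, so over-addition should not occur and the α-centre (C7) should stay intact.

**Step 5**
Reactants: 8 (S)-5-(hydroxymethyl)-2,10-dimethylundeca-2,9-dien-6-one; 9 2,2,6-trimethyl-4H-1,3-dioxin-4-one
Product: 11 (R)-3-acetyl-5-(3-methylbut-2-en-1-yl)-4-(4-methylpent-3-en-1-yl)-5,6-dihydro-2H-pyran-2-one, via acetoacetate 10 (not isolated)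
Conditions: 9, PhMe, 110 °C (acetone distilled off); then TiCl4, pyridine, THF, 0 °C → rt
Reagents that add atoms: none
Why: Thermolysis of the dioxinone gives acetylketene, which acylates the primary alcohol, and the intramolecular (six-membered) Knoevenagel condensation of the acetoacetate with the C8 ketone under TiCl4/pyridine should close the unsaturated δ-lactone without an amine that could enolise the ketone towards C7; no new stereocenter.

**Step 6**
Reactants: 11 (R)-3-acetyl-5-(3-methylbut-2-en-1-yl)-4-(4-methylpent-3-en-1-yl)-5,6-dihydro-2H-pyran-2-one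
Product: 12 (4S,5R)-3-acetyl-4-methyl-5-(3-methylbut-2-en-1-yl)-4-(4-methylpent-3-en-1-yl)tetrahydro-2H-pyran-2-one (C3 epimers and enol)
Conditions: Me2CuLi (from MeLi, CuI), Et2O/THF, −78 → −40 °C; aq. NH4Cl
Reagents that add atoms: lithium dimethylcuprate, C[Cu-]C.[Li+]
Why: Conjugate addition of a Gilman cuprate to a doubly activated alkylidene β-keto lactone should place methyl on C8 anti to the neighbouring C7 prenyl group (as in 4-substituted cyclohexenones), which sets the quaternary C8 as (S).

**Step 7**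
Reactants: 12 (4S,5R)-3-acetyl-4-methyl-5-(3-methylbut-2-en-1-yl)-4-(4-methylpent-3-en-1-yl)tetrahydro-2H-pyran-2-one; 13 3-methylbut-2-en-1-yl acetate (prenyl acetate)
Product: 14 (3R,4S,5R)-3-acetyl-4-methyl-3,5-bis(3-methylbut-2-en-1-yl)-4-(4-methylpent-3-en-1-yl)tetrahydro-2H-pyran-2-one
Conditions: NaH, THF, 0 °C; then 13, Pd(PPh3)4 (5 mol %), rt → 50 °C
Reagents that add atoms: none
Why: Tsuji–Trost allylation of the β-keto lactone enolate should occur at carbon (O-allylation is reversible under the catalyst) and at the unsubstituted terminus of the prenyl palladium complex, from the enolate face that carries the C8 methyl and C7–H and not the C8 homoprenyl and C7 prenyl chains, so that lactone C3 (the later C1) becomes (R) with acetyl cis to both chains.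

**Step 8**
Reactants: 15 methyl 3-hydroxybenzoate
Product: 16 methyl 3-(triisopropylsilyloxy)benzoate
Conditions: i-Pr3SiCl, imidazole, DMF, rt
Reagents that add atoms: triisopropylsilyl chloride, CC(C)[Si](Cl)(C(C)C)C(C)C
Why: Standard silylation of a phenol with a silyl chloride and imidazole; the triisopropylsilyl ether is chosen because it should resist the lithium amide bases of steps 9 and 11 and is removed by fluoride.

**Step 9**
Reactants: 14 (3R,4S,5R)-3-acetyl-4-methyl-3,5-bis(3-methylbut-2-en-1-yl)-4-(4-methylpent-3-en-1-yl)tetrahydro-2H-pyran-2-one; 16 methyl 3-(triisopropylsilyloxy)benzoate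
Product: 17 1-[(3R,4S,5R)-4-methyl-3,5-bis(3-methylbut-2-en-1-yl)-4-(4-methylpent-3-en-1-yl)-2-oxotetrahydro-2H-pyran-3-yl]-3-[3-(triisopropylsilyloxy)phenyl]propane-1,3-dione
Conditions: LiN(SiMe3)2 (3 equiv), THF, −78 °C; then 16, −78 °C → rt; aq. HCl (0.5 M)
Reagents that add atoms: none
Why: Crossed Claisen condensation: the acetyl group is the only enolisable position of 14, and its lithium enolate should be acylated by the non-enolisable aryl ester to give the 1,3-diketone as its enolate, which protects it from retro-Claisen cleavage; no stereocenter is touched.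

**Step 10**
Reactants: 17 1-[(3R,4S,5R)-4-methyl-3,5-bis(3-methylbut-2-en-1-yl)-4-(4-methylpent-3-en-1-yl)-2-oxotetrahydro-2H-pyran-3-yl]-3-[3-(triisopropylsilyloxy)phenyl]propane-1,3-dione; 1 5-methylhex-4-enoic acid
Product: 19 7-methyl-1-[(3R,4S,5R)-4-methyl-3,5-bis(3-methylbut-2-en-1-yl)-4-(4-methylpent-3-en-1-yl)-2-oxotetrahydro-2H-pyran-3-yl]-2-[3-(triisopropylsilyloxy)benzoyl]oct-6-ene-1,3-dione, via 5-methylhex-4-enoyl chloride 18 (not isolated)
Conditions: 1, (COCl)2, DMF (cat.), CH2Cl2, 0 °C → rt, concentrate; then 17, MgCl2, Et3N, MeCN, 0 °C → rt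
Reagents that add atoms: none
Why: C-acylation of the magnesium chelate of a 1,3-diketone by an acid chloride (MgCl2/amine method) should acylate the central carbon (the future C3) and so install C4, C5 and the C5 prenyl group as a 2-acyl-1,3-diketone; the new triacylmethane carbon is enolised and not a stereocenter.

**Step 11**
Reactants: 19 7-methyl-1-[(3R,4S,5R)-4-methyl-3,5-bis(3-methylbut-2-en-1-yl)-4-(4-methylpent-3-en-1-yl)-2-oxotetrahydro-2H-pyran-3-yl]-2-[3-(triisopropylsilyloxy)benzoyl]oct-6-ene-1,3-dione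
Product: 22 (1S,5S,7S,8S)-4-hydroxy-8-methyl-1,5,7-tris(3-methylbut-2-en-1-yl)-8-(4-methylpent-3-en-1-yl)-3-[3-(triisopropylsilyloxy)benzoyl]bicyclo[3.3.1]non-3-ene-2,9-dione, via hydroxy trione 20 (not isolated), via tosylate 21 (not isolated)
Conditions: LiTMP (lithium 2,2,6,6-tetramethylpiperidide, 3.1 equiv), THF, −78 → −20 °C; then Ts2O (1.05 equiv), −78 °C → rt, then 45 °C; aq. HCl (0.5 M), 0 °C
Reagents that add atoms: none
Why: Proposed new method: LiTMP should convert the β-tricarbonyl unit of 19 into its dianion by γ-deprotonation at C5 (as known for 2-acylcyclohexane-1,3-diones and 3-acyltetramic acids), and the C5 carbanion attacks the lactone carbonyl C9 in a 6-exo-trig Claisen acylation whose tetrahedral intermediate expels the C6 alkoxide, so that ring B is closed as a dearomatised acylphloroglucinol and the third equivalent of base removes the new, doubly activated C5–H, which makes the acyl transfer irreversible. The closest known reaction types are the γ-acylation of β-dicarbonyl polyanions by esters (the laboratory form of the polyketide Claisen cyclisation to acylphloroglucinols) and, for the second ring, the alkylative dearomatisation–annulation of acylphloroglucinols, in which alkyl-bearing ring carbons are C-alkylated to bridgehead quaternary centres. The freed primary alkoxide is the only localised oxyanion and should be tosylated by Ts2O in preference to the delocalised, lithium-chelated enolate oxygens, after which C5 displaces the tosylate at C6 in a 6-(enolendo)-exo-tet alkylation that closes ring A. The only new stereocentre, C5, is dictated by the substrate: the tether C8–C7–C6 hangs from C1 on one face of ring B and can reach C5 only on that face, so (5S) follows from the C1 configuration fixed in step 7, while C1, C7 and C8 are not enolisable and are not touched. The selectivities needed are C5 over C3 and carbon over oxygen: C3 is the aroyl-bearing centre of a tricarbonyl anion, which C-alkylates poorly, whereas C5 is the last-deprotonated and most basic site, lithium in THF holds the enolate oxygens, and attack of C3 on C9 would need a four-membered ring. The lactone keeps C6 masked as an ester oxygen until the C5–C9 bond exists, which prevents a premature six-membered alkylation at C3 or at oxygen of the open-chain tricarbonyl anion.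

**Step 12**
Reactants: 22 (1S,5S,7S,8S)-4-hydroxy-8-methyl-1,5,7-tris(3-methylbut-2-en-1-yl)-8-(4-methylpent-3-en-1-yl)-3-[3-(triisopropylsilyloxy)benzoyl]bicyclo[3.3.1]non-3-ene-2,9-dione
Product: 23 (1S,5S,7S,8S)-4-hydroxy-3-(3-hydroxybenzoyl)-8-methyl-1,5,7-tris(3-methylbut-2-en-1-yl)-8-(4-methylpent-3-en-1-yl)bicyclo[3.3.1]non-3-ene-2,9-dione (CNP0406274.1)
Conditions: Bu4NF, AcOH, THF, 0 °C
Reagents that add atoms: none
Why: Fluoride-mediated cleavage of the aryl silyl ether, buffered with acetic acid, should leave the enolised trione and the four trisubstituted alkenes untouched; no stereocenter is affected.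

**Compound list**

1 | 5-methylhex-4-enoic acid | CC(C)=CCCC(=O)O | starting material
2 | (R)-4-benzyloxazolidin-2-one | O=C1N[C@H](Cc2ccccc2)CO1 | starting material
3 | (R)-4-benzyl-3-(5-methylhex-4-enoyl)oxazolidin-2-one | CC(C)=CCCC(=O)N1[C@H](Cc2ccccc2)COC1=O | intermediate
4 | (R)-4-benzyl-3-[(S)-2-(hydroxymethyl)-5-methylhex-4-enoyl]oxazolidin-2-one | CC(C)=CC[C@@H](CO)C(=O)N1[C@H](Cc2ccccc2)COC1=O | intermediate
5 | (S)-2-(hydroxymethyl)-N-methoxy-N,5-dimethylhex-4-enamide | CC(C)=CC[C@@H](CO)C(=O)N(C)OC | intermediate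
6 | 5-bromo-2-methylpent-2-ene | CC(C)=CCCBr | starting material
7 | 4-methylpent-3-en-1-ylmagnesium bromide | CC(C)=CCC[Mg]Br | intermediate
8 | (S)-5-(hydroxymethyl)-2,10-dimethylundeca-2,9-dien-6-one | CC(C)=CC[C@@H](CO)C(=O)CCC=C(C)C | intermediate
9 | 2,2,6-trimethyl-4H-1,3-dioxin-4-one | CC1=CC(=O)OC(C)(C)O1 | starting material
10 | (S)-7-methyl-2-(3-methylbut-2-en-1-yl)-3-oxooct-6-en-1-yl 3-oxobutanoate | CC(C)=CC[C@@H](COC(=O)CC(C)=O)C(=O)CCC=C(C)C | intermediate
11 | (R)-3-acetyl-5-(3-methylbut-2-en-1-yl)-4-(4-methylpent-3-en-1-yl)-5,6-dihydro-2H-pyran-2-one | O=C1OC[C@H](CC=C(C)C)C(CCC=C(C)C)=C1C(C)=O | intermediate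
12 | (4S,5R)-3-acetyl-4-methyl-5-(3-methylbut-2-en-1-yl)-4-(4-methylpent-3-en-1-yl)tetrahydro-2H-pyran-2-one (C3 epimers and enol) | O=C1OC[C@H](CC=C(C)C)[C@](C)(CCC=C(C)C)C1C(C)=O | intermediate
13 | 3-methylbut-2-en-1-yl acetate (prenyl acetate) | CC(=O)OCC=C(C)C | starting material
14 | (3R,4S,5R)-3-acetyl-4-methyl-3,5-bis(3-methylbut-2-en-1-yl)-4-(4-methylpent-3-en-1-yl)tetrahydro-2H-pyran-2-one | O=C1OC[C@H](CC=C(C)C)[C@](C)(CCC=C(C)C)[C@]1(CC=C(C)C)C(C)=O | intermediate
15 | methyl 3-hydroxybenzoate | COC(=O)c1cccc(O)c1 | starting material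
16 | methyl 3-(triisopropylsilyloxy)benzoate | COC(=O)c1cccc(O[Si](C(C)C)(C(C)C)C(C)C)c1 | intermediate
17 | 1-[(3R,4S,5R)-4-methyl-3,5-bis(3-methylbut-2-en-1-yl)-4-(4-methylpent-3-en-1-yl)-2-oxotetrahydro-2H-pyran-3-yl]-3-[3-(triisopropylsilyloxy)phenyl]propane-1,3-dione | O=C1OC[C@H](CC=C(C)C)[C@](C)(CCC=C(C)C)[C@]1(CC=C(C)C)C(=O)CC(=O)c1cccc(O[Si](C(C)C)(C(C)C)C(C)C)c1 | intermediate
18 | 5-methylhex-4-enoyl chloride | CC(C)=CCCC(Cl)=O | intermediate
19 | 7-methyl-1-[(3R,4S,5R)-4-methyl-3,5-bis(3-methylbut-2-en-1-yl)-4-(4-methylpent-3-en-1-yl)-2-oxotetrahydro-2H-pyran-3-yl]-2-[3-(triisopropylsilyloxy)benzoyl]oct-6-ene-1,3-dione | O=C1OC[C@H](CC=C(C)C)[C@](C)(CCC=C(C)C)[C@]1(CC=C(C)C)C(=O)C(C(=O)CCC=C(C)C)C(=O)c1cccc(O[Si](C(C)C)(C(C)C)C(C)C)c1 | intermediate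
20 | (6S)-3,5-dihydroxy-6-[(2R,3S)-1-hydroxy-3,7-dimethyl-2-(3-methylbut-2-en-1-yl)oct-6-en-3-yl]-4,6-bis(3-methylbut-2-en-1-yl)-2-[3-(triisopropylsilyloxy)benzoyl]cyclohexa-2,4-dien-1-one (hydroxy trione, dienol tautomer) | OC[C@H](CC=C(C)C)[C@](C)(CCC=C(C)C)[C@]1(CC=C(C)C)C(=O)C(C(=O)c2cccc(O[Si](C(C)C)(C(C)C)C(C)C)c2)=C(O)C(CC=C(C)C)=C1O | intermediate
21 | p-toluenesulfonate of the primary alcohol of 20 | Cc1ccc(cc1)S(=O)(=O)OC[C@H](CC=C(C)C)[C@](C)(CCC=C(C)C)[C@]1(CC=C(C)C)C(=O)C(C(=O)c2cccc(O[Si](C(C)C)(C(C)C)C(C)C)c2)=C(O)C(CC=C(C)C)=C1O | intermediate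
22 | (1S,5S,7S,8S)-4-hydroxy-8-methyl-1,5,7-tris(3-methylbut-2-en-1-yl)-8-(4-methylpent-3-en-1-yl)-3-[3-(triisopropylsilyloxy)benzoyl]bicyclo[3.3.1]non-3-ene-2,9-dione | CC(C)=CCC[C@@]1(C)[C@@H](CC=C(C)C)C[C@]2(CC=C(C)C)C(=O)[C@@]1(CC=C(C)C)C(=O)C(C(=O)c1cccc(O[Si](C(C)C)(C(C)C)C(C)C)c1)=C2O | intermediate
23 | (1S,5S,7S,8S)-4-hydroxy-3-(3-hydroxybenzoyl)-8-methyl-1,5,7-tris(3-methylbut-2-en-1-yl)-8-(4-methylpent-3-en-1-yl)bicyclo[3.3.1]non-3-ene-2,9-dione | CC(C)=CCC[C@@]1(C)[C@@H](CC=C(C)C)C[C@]2(CC=C(C)C)C(=O)[C@@]1(CC=C(C)C)C(=O)C(C(=O)c1cccc(O)c1)=C2O | target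

**Step count and risks**

Total step count: 12. Longest linear sequence: 11 steps (steps 1–7 and 9–12, from 1 and 2; step 8 is a one-step side branch).

Steps most likely to fail:

1. Step 11. What may go wrong: sulfonylation of an enolate oxygen in competition with the alkoxide, or O-alkylation (closure to a cyclic enol ether through the C9 or C2 oxygen) instead of C-alkylation at C5 when ring A closes. Fallback with known chemistry, from 19 back to 22: the Claisen ring switch is run alone (LiTMP, THF, −78 → −20 °C) and quenched cold with AcOH, so that hydroxy trione 20 is isolated. Its primary alcohol is converted by an Appel reaction (PPh3, I2, imidazole, CH2Cl2, 0 °C) into the primary iodide F1. F1 is then cyclised under protic alkylative-dearomatisation conditions (aq. LiOH, THF, 0 °C → rt), where hydrogen bonding to the enolate oxygens should favour C-alkylation at C5, to give 22.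

2. Step 5. What may go wrong: loss of configuration at C7 by enolisation of the C8 ketone, or β-elimination of the acetoacetate, during the Knoevenagel condensation. Fallback, from 4 back to 11 (steps 3 and 4 are bypassed): the alcohol of 4 is acetoacetylated with 9 (PhMe, 110 °C) to the imide acetoacetate F2. A Lacey–Dieckmann cyclisation onto the imide carbonyl (KOt-Bu, THF, 0 °C) releases auxiliary 2 and gives the 3-acetyl-4-hydroxy lactone F3, whose tricarbonyl anion shields C7. Sulfonylation (Tf2O, Et3N, CH2Cl2, −78 °C) gives the enol triflate F4, and Negishi coupling with the zinc reagent made from 7 and ZnCl2 (Pd(PPh3)4, THF, rt) installs the homoprenyl group and gives 11.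

3. Step 7. What may go wrong: attack at the substituted terminus of the prenyl palladium complex (reverse prenylation) or poor conversion at the hindered carbon between the lactone and the new quaternary centre. Fallback, from 12 back to 14: Tsuji–Trost allylation with allyl acetate (NaH, Pd(PPh3)4, THF), whose symmetrical allyl complex has no regiochemical choice and is smaller, gives the allyl lactone F5. Cross-metathesis of F5 with 2-methylbut-2-ene (second-generation Grubbs catalyst, CH2Cl2, 40 °C) turns the allyl group into prenyl and gives 14.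

**Further compounds**

F1 | step 11 | (6S)-3,5-dihydroxy-6-[(2R,3S)-1-iodo-3,7-dimethyl-2-(3-methylbut-2-en-1-yl)oct-6-en-3-yl]-4,6-bis(3-methylbut-2-en-1-yl)-2-[3-(triisopropylsilyloxy)benzoyl]cyclohexa-2,4-dien-1-one | IC[C@H](CC=C(C)C)[C@](C)(CCC=C(C)C)[C@]1(CC=C(C)C)C(=O)C(C(=O)c2cccc(O[Si](C(C)C)(C(C)C)C(C)C)c2)=C(O)C(CC=C(C)C)=C1O
F2 | step 5 | (S)-2-{[(R)-4-benzyl-2-oxooxazolidin-3-yl]carbonyl}-5-methylhex-4-en-1-yl 3-oxobutanoate | CC(C)=CC[C@@H](COC(=O)CC(C)=O)C(=O)N1[C@H](Cc2ccccc2)COC1=O
F3 | step 5 | (S)-3-acetyl-4-hydroxy-5-(3-methylbut-2-en-1-yl)-5,6-dihydro-2H-pyran-2-one | O=C1OC[C@H](CC=C(C)C)C(O)=C1C(C)=O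
F4 | step 5 | (S)-3-acetyl-5-(3-methylbut-2-en-1-yl)-2-oxo-5,6-dihydro-2H-pyran-4-yl trifluoromethanesulfonate | O=C1OC[C@H](CC=C(C)C)C(OS(=O)(=O)C(F)(F)F)=C1C(C)=O
F5 | step 7 | (3R,4S,5R)-3-acetyl-3-allyl-4-methyl-5-(3-methylbut-2-en-1-yl)-4-(4-methylpent-3-en-1-yl)tetrahydro-2H-pyran-2-one | O=C1OC[C@H](CC=C(C)C)[C@](C)(CCC=C(C)C)[C@]1(CC=C)C(C)=O
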